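**Remark (assumption).** Positions are numbered as in the cembrane skeleton of the target, also in open-chain intermediates: ring carbons C1–C14, lactone carbons C15 (α), C16 (C=O) and C17 (=CH2), methyl carbons C18 (on C4), C19 (on C8, later the exo-methylene) and C20 (on C12). The L-fructose-derived enantiomer of the Shi ketone ("ent-Shi ketone", made from L-sorbose) is taken to be available.

## Analysis of the target

Compound 26 is a cembranolide: a 14-membered carbocycle (C1–C14) trans-fused across C1/C14 to an α-methylene-γ-butyrolactone (O14–C16(=O)–C15(=C17H2)–C1). It has six stereocentres: 1R, 3S, 4S, 7R, 13S and 14R. C13, C14 and C1 are contiguous; the acetoxy group on C13 and the lactone oxygen on C14 are anti, and H1 and H14 are trans. The 3S,4S epoxide is the trans-epoxide of an E-trisubstituted alkene one carbon away from C1. The 7R hydroperoxide, allylic to the C8 exo-methylene, is remote from every other centre, so its configuration cannot be relayed through the ring. The sensitive groups are the secondary allylic hydroperoxide (reductants, base, acid, metals), the methylene lactone (Michael acceptor), the trisubstituted epoxide (acid and internal nucleophiles at C7) and the allylic acetate. The difficulties are the macrocyclisation, the trans ring fusion, the differentiation of three trisubstituted alkenes of a terpenoid chain, and the need to bring in the hydroperoxide last. The strategy rests on the C1–C2 bond: it joins an allylic carbon (C2, next to the C3=C4 alkene from which the epoxide is made) to the β-carbon of the methylene lactone, so an allyl radical can be added to a butenolide that carries a radical leaving group on C17, closing the carbocycle and revealing C15=C17 in one event.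

## Retrosynthetic reasoning

**C7–OO bond.** Target 26 is traced to the 7S alcohol 24 through its sulfonate 25. The C7–O bond is exchanged with inversion, so the alcohol must be 7S. This is done last because no other operation of the route (tin radical chain, phosphine, base) would leave a hydroperoxide intact.

**C3–O and C4–O bonds.** Alcohol 24 comes from silyl ether 23, and 23 from triene 22. The epoxide cannot be present earlier, because the C3=C4 alkene is what makes C2 allylic in the ring closure. The forward reaction has to pick C3=C4 among four alkenes and one of its faces; a chiral dioxirane is asked to do both, the other alkenes being 1,1-disubstituted, acceptor-substituted or deactivated by the allylic acetate. The C7 silyl ether is kept through this step to shield the C8 methylene.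

**C1–C2 bond (ring closure).** Macrocycle 22 is opened to bromide 21. Other ring bonds (for example C12–C13 or C4–C5) would leave the lactone methylene to be built separately; C1–C2 is the one bond whose formation can also create the C1 stereocentre and the C15=C17 alkene. The forward reaction needs an allyl radical that bonds through C2 and not C4, attack on the butenolide face anti to the C14 substituent, and expulsion of the sulfonyl group from the adduct radical.

**C2–Br and C2–O protection.** Bromide 21 comes from alcohol 20 by Appel bromination, and 20 from its 4-methoxybenzyl ether 19. The bromide is made last because it would not survive the aldol and acylation steps. An ether is used at C2 because it has to be removed in the presence of the C13 acetate.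

**C13–C14 bond.** Acetate 19 comes from alcohol 18, which is cut into enal 10 and silyloxyfuran 16 (vinylogous aldol; the silicon-bound adduct 17 is hydrolysed on work-up). Both C13 and C14 are created here, so the forward reaction must control the aldehyde face by a catalyst and give the anti adduct.

**Butenolide fragment.** Furan 16 is the silyl dienol ether of butenolide 15. Its C17–S bond and ring unsaturation come from addition of the sulfonyl group of 12 across the exocyclic alkene of lactone 11, followed by dehydroiodination of 13 and alkene migration in 14.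

**C7 stereocentre and C8 methylene.** Aldehyde 10 is traced through hydroxy aldehyde 9 and diol 8 to the 7S,8S-epoxide 6 of the central alkene. Isomerisation of the epoxide (through 7) keeps the C7–O bond and moves the double bond into the C19 methyl group. Epoxide 6 comes from triene 5, in which the central alkene is the only one without an allylic oxygen substituent.

**Chain.** Triene 5 is the acetate of allylic alcohol 4, which arises by allylic oxidation of the terminal E-methyl group of ether 2 (over-oxidised enal 3 is reduced back). Ether 2 is made from farnesol 1, which supplies C2–C13, C18–C20 and all three E-alkenes.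

## Alternatives that were turned down

**Alternative 1:** The disconnection is C4–C5 together with the C3–O bond of the epoxide. The chain is split into the (3R)-α-chloro ketone A2 and the homoallylic Grignard reagent A3. In the forward step A3 adds to the C4 ketone of A2 and the alkoxide displaces chloride at C3 with inversion, giving epoxide A1.
- For it: the union is convergent, and the epoxide configuration follows from a stereocentre made beforehand. On this point it is stronger than the chosen route, whose step 15 relies on reagent control on a conformationally biased ring.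
- Against it: the step closes no carbocycle, and A1 still lacks the ring and the methylene. The organomagnesium reagent must distinguish the ketone from the lactone carbonyl of A2, A2 can epimerise at C3, and the facial selectivity of addition to a methyl ketone next to a chloride (Cornforth-type control) is not secure. The C7=C8 alkene of A1 must later be turned into the 7R hydroperoxide with neither site nor face control.
- Comparison: in place of early epoxide control, the chosen strategy closes the ring, sets C1 and forms the methylene in one step, and fixes C7 on the open chain.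

**Alternative 2:** The disconnection is the lactone bonds C16–O14 and C15–C16, leading back to the macrocyclic trans-homopropargylic alcohol A5. In the forward step divalent palladium under CO alkoxycarbonylates O14 and inserts the alkyne, giving methylene lactone A4.
- For it: this is a known reaction class, it is mild, and it makes the Michael acceptor at the very end with all ring stereocentres already in place. In precedent it is stronger than the chosen key step.
- Against it: A5, with its ring, epoxide, two alkenes and the trans C1-ethynyl/C14-hydroxyl pair, must be assembled by a separate macrocyclisation, which costs steps. A terminal alkyne and an epoxide are exposed to palladium. A4 still holds C7=C8, which must be distinguished from C11=C12 and oxidised at C7 with no stereochemical handle.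
- Comparison: the chosen strategy merges ring closure and methylene formation and needs no separate lactone annulation.

**Alternative 3:** The disconnection is C12–C13, leading to ynal A7. In the forward step zerovalent nickel (Ni(cod)2), an N-heterocyclic carbene and Et3SiH couple aldehyde and alkyne reductively, giving the E-allylic silyl ether A6.
- For it: the reaction type is established for macrocycles and builds the ring, the trisubstituted E-alkene and the C13 carbinol at once. For the reliability of the ring closure it is stronger than the chosen step.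
- Against it: whether C12 or C11 bonds to the aldehyde depends on the ligand. The C13 configuration rests on induction from C14 in an α-oxygenated aldehyde that epimerises easily. The lactone of A6 is saturated, so an enolate α-methylenation is needed in the presence of the epoxide, then silyl-to-acetate exchange, and C7 is again unresolved.
- Comparison: more steps follow ring closure; the chosen route delivers the methylene lactone directly and sets C13/C14 before the ring is closed.

Key step: step 14

## Route

Step 1
Reactants: 1 (2E,6E)-farnesol
Product: 2 (2E,6E)-farnesyl 4-methoxybenzyl ether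
Conditions: NaH, 4-MeOC6H4CH2Cl, Bu4NI (cat.), THF/DMF, 0 °C → rt
Reagents that add atoms: 4-methoxybenzyl chloride, COc1ccc(CCl)cc1
Why: Williamson etherification of the primary allylic alkoxide. The ether masks C2–O until the bromide is needed, is orthogonal to the later acetate and silyl ether, and inductively deactivates C3=C4 toward the oxidations that follow.

Step 2
Reactants: 2 (2E,6E)-farnesyl 4-methoxybenzyl ether
Product: 4 (2E,6E,10E)-12-(4-methoxybenzyloxy)-2,6,10-trimethyldodeca-2,6,10-trien-1-ol, via enal 3 (not isolated)
Conditions: SeO2 (cat.), tBuOOH, salicylic acid (cat.), CH2Cl2, rt; then NaBH4, MeOH, 0 °C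
Reagents that add atoms: selenium dioxide, O=[Se]=O (oxygen carrier); tert-butyl hydroperoxide, CC(C)(C)OO (terminal oxygen source)
Why: Riley allylic oxidation (ene reaction, then [2,3]-shift) attacks the most electron-rich and least hindered terminal alkene at its E-methyl group and gives the E-allylic alcohol (C13–OH). Over-oxidised enal 3 is returned to 4 by the borohydride treatment.

Step 3
Reactants: 4 (2E,6E,10E)-12-(4-methoxybenzyloxy)-2,6,10-trimethyldodeca-2,6,10-trien-1-ol
Product: 5 (2E,6E,10E)-12-(4-methoxybenzyloxy)-2,6,10-trimethyldodeca-2,6,10-trienyl acetate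
Conditions: Ac2O, pyridine, DMAP (cat.), CH2Cl2, 0 °C → rt
Reagents that add atoms: acetic anhydride, CC(=O)OC(C)=O
Why: Acylation of the primary alcohol. The allylic acetate switches off C11=C12 toward electrophilic oxidants, so the central alkene is the only one without an allylic oxygen.

Step 4
Reactants: 5 (2E,6E,10E)-12-(4-methoxybenzyloxy)-2,6,10-trimethyldodeca-2,6,10-trienyl acetate
Product: 6 (2E,10E)-(6S,7S)-6,7-epoxy-12-(4-methoxybenzyloxy)-2,6,10-trimethyldodeca-2,10-dienyl acetate (cembrane 7S,8S)
Conditions: ent-Shi ketone (L-fructose-derived, 0.3 equiv), KHSO5 (as 2KHSO5·KHSO4·K2SO4), K2CO3, Bu4NHSO4, MeCN/CH2(OMe)2/aq. Na2B4O7–Na2EDTA buffer, 0 °C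
Reagents that add atoms: potassium peroxymonosulfate, [K+].[O-]S(=O)(=O)OO
Why: Shi epoxidation. The electrophilic chiral dioxirane should choose the central alkene because both flanking alkenes are deactivated by allylic oxygen. The spiro transition state of the L-fructose-derived ketone should deliver oxygen to the face of the E-trisubstituted alkene that gives the S,S trans-epoxide (the D-fructose ketone gives R,R).

Step 5
Reactants: 6 (2E,10E)-(6S,7S)-6,7-epoxy-12-(4-methoxybenzyloxy)-2,6,10-trimethyldodeca-2,10-dienyl acetate
Product: 8 (2E,7S,10E)-12-(4-methoxybenzyloxy)-2,10-dimethyl-6-methylidenedodeca-2,10-diene-1,7-diol, via hydroxy acetate 7 (not isolated)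
Conditions: Al(OiPr)3, PhMe, 110 °C; aq. KNaC4H4O6 work-up; then K2CO3, MeOH, rt
Reagents that add atoms: none
Why: Epoxide-to-allylic-alcohol isomerisation: aluminium binds the epoxide oxygen, the tertiary C8–O bond breaks and an isopropoxide ligand removes a proton through a cyclic transition state, preferentially from the unhindered C19 methyl group, so the exo-methylene alcohol forms with the C7–O bond and its 7S configuration untouched. A hindered aluminium amide is avoided because it tends to take the proton from the group cis to the epoxide hydrogen (C9 here); any exchange of the acetate under these conditions is made irrelevant by the methanolysis that follows.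

Step 6
Reactants: 8 (2E,7S,10E)-12-(4-methoxybenzyloxy)-2,10-dimethyl-6-methylidenedodeca-2,10-diene-1,7-diol
Product: 9 (2E,7S,10E)-7-hydroxy-12-(4-methoxybenzyloxy)-2,10-dimethyl-6-methylidenedodeca-2,10-dienal
Conditions: TEMPO (cat.), PhI(OAc)2, CH2Cl2, rt
Reagents that add atoms: none
Why: Oxoammonium oxidation is much faster for the primary allylic alcohol than for the hindered secondary one, so the E-enal forms without touching C7–OH and without E/Z isomerisation.

Step 7
Reactants: 9 (2E,7S,10E)-7-hydroxy-12-(4-methoxybenzyloxy)-2,10-dimethyl-6-methylidenedodeca-2,10-dienal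
Product: 10 (2E,7S,10E)-7-(tert-butyldimethylsilyloxy)-12-(4-methoxybenzyloxy)-2,10-dimethyl-6-methylidenedodeca-2,10-dienal
Conditions: TBSCl, imidazole, DMAP (cat.), DMF, rt
Reagents that add atoms: tert-butyldimethylsilyl chloride, CC(C)(C)[Si](C)(C)Cl
Why: Silylation of the secondary allylic alcohol under conditions that leave the enal alone. The silyl ether survives Lewis acid at low temperature, DDQ, the Appel reaction, the radical chain and the second epoxidation.

Step 8
Reactants: 11 3-methylideneoxolan-2-one (α-methylene-γ-butyrolactone); 12 sodium benzenesulfinate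
Product: 15 3-(phenylsulfonylmethyl)furan-2(5H)-one, via iodosulfone 13 (not isolated), via vinyl sulfone 14 (not isolated)
Conditions: I2, CH2Cl2/H2O, rt, visible light; then Et3N, EtOAc, reflux
Reagents that add atoms: none
Why: Iodosulfonylation–dehydroiodination as practised on 2-substituted acrylates: PhSO2I formed in the flask adds by a radical chain (sulfonyl to the CH2 terminus, iodine to the α-carbon). The amine removes HI to give the vinyl sulfone, which equilibrates to the more stable allyl sulfone, here the endocyclic butenolide.

Step 9
Reactants: 15 3-(phenylsulfonylmethyl)furan-2(5H)-one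
Product: 16 2-(tert-butyldimethylsilyloxy)-3-(phenylsulfonylmethyl)furan
Conditions: TBSOTf, Et3N, CH2Cl2, 0 °C
Reagents that add atoms: tert-butyldimethylsilyl trifluoromethanesulfonate, CC(C)(C)[Si](C)(C)OS(=O)(=O)C(F)(F)F
Why: Soft enolisation: O-silylation of the lactone carbonyl and loss of H5 give the aromatic 2-silyloxyfuran. Deprotonation at the sulfonyl-bearing CH2 would not lead to an aromatic product and is not expected to compete.

Step 10
Reactants: 10 (2E,7S,10E)-7-(tert-butyldimethylsilyloxy)-12-(4-methoxybenzyloxy)-2,10-dimethyl-6-methylidenedodeca-2,10-dienal; 16 2-(tert-butyldimethylsilyloxy)-3-(phenylsulfonylmethyl)furan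
Product: 18 (5R)-5-[(1S,2E,7S,10E)-7-(tert-butyldimethylsilyloxy)-1-hydroxy-12-(4-methoxybenzyloxy)-2,10-dimethyl-6-methylidenedodeca-2,10-dienyl]-3-(phenylsulfonylmethyl)furan-2(5H)-one, via trichlorosilyl ether 17 (not isolated)
Conditions: SiCl4 (1.1 equiv), (R,R)-binaphthyldiamine-derived bisphosphoramide (5 mol %), iPr2NEt (10 mol %), CH2Cl2, −78 °C; aq. KF/NaHCO3
Reagents that add atoms: none
Why: Catalytic asymmetric vinylogous Mukaiyama aldol reaction under Lewis-base-activated SiCl4, a system suited to α-branched conjugated aldehydes; the furan reacts at C5 (cembrane C14). The chiral silicon cation should expose the Re face of the aldehyde (13S), and an open antiperiplanar transition state should give the anti adduct (14R); if either sense proves reversed, the antipodal catalyst or the fallback given below is used.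

Step 11
Reactants: 18 (13S,14R)-aldol adduct
Product: 19 (5R)-5-[(1S,2E,7S,10E)-1-acetoxy-7-(tert-butyldimethylsilyloxy)-12-(4-methoxybenzyloxy)-2,10-dimethyl-6-methylidenedodeca-2,10-dienyl]-3-(phenylsulfonylmethyl)furan-2(5H)-one
Conditions: Ac2O, pyridine, DMAP (cat.), CH2Cl2, 0 °C
Reagents that add atoms: acetic anhydride, CC(=O)OC(C)=O
Why: Acylation of the secondary allylic alcohol with retention; low temperature and a short reaction time keep the acidic H14 of the butenolide in place.

Step 12
Reactants: 19 (13S,14R)-acetate 4-methoxybenzyl ether
Product: 20 (5R)-5-[(1S,2E,7S,10E)-1-acetoxy-7-(tert-butyldimethylsilyloxy)-12-hydroxy-2,10-dimethyl-6-methylidenedodeca-2,10-dienyl]-3-(phenylsulfonylmethyl)furan-2(5H)-one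
Conditions: DDQ, CH2Cl2/pH 7 buffer, 0 °C
Reagents that add atoms: none
Why: Oxidative cleavage of the 4-methoxybenzyl ether by benzylic hydride abstraction and hydrolysis; acetate, silyl ether, sulfone and the unactivated alkenes are inert to DDQ under buffered conditions.

Step 13
Reactants: 20 C2 allylic alcohol
Product: 21 (5R)-5-[(1S,2E,7S,10E)-1-acetoxy-12-bromo-7-(tert-butyldimethylsilyloxy)-2,10-dimethyl-6-methylidenedodeca-2,10-dienyl]-3-(phenylsulfonylmethyl)furan-2(5H)-one
Conditions: CBr4, PPh3 (added last), 2,6-lutidine (cat.), CH2Cl2, −20 → 0 °C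
Reagents that add atoms: carbon tetrabromide, BrC(Br)(Br)Br
Why: Appel bromination: SN2 displacement at the primary carbon of the oxyphosphonium ion gives the E-allylic bromide without transposition. The phosphine is consumed by CBr4 before it can add to the butenolide, and the bromide is used at once.

Step 14
Reactants: 21 seco allylic bromide with 3-(phenylsulfonylmethyl)butenolide
Product: 22 (1R,7S,13S,14R,3E,11E)-13-acetoxy-7-(tert-butyldimethylsilyloxy)cembra-3,8(19),11,15(17)-tetraen-16,14-olide
Conditions: (Bu3Sn)2 (1.2 equiv), hν (sunlamp, Pyrex), PhH (0.002 M), 80 °C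
Reagents that add atoms: none
Why: Proposed new method: photolysis of (Bu3Sn)2 gives Bu3Sn•, which abstracts bromine from 21; the nucleophilic allyl radical (spin at C2 and C4) adds through its unhindered primary terminus C2 to the electron-poor β-carbon C1 of the butenolide, and the tertiary C15 radical loses PhSO2• by β-scission of the C17–S bond, which creates the C15=C17 methylene without a hydrogen donor. PhSO2• attacks the ditin to give Bu3SnO2SPh and a new Bu3Sn•, so the chain runs on tin and no tin hydride that could reduce the allyl radical is present. The closest known reaction types are allyl-radical macrocyclisation onto enones under tin hydride and intermolecular radical allyl transfer to 2-(sulfonylmethyl)acrylates; their combination on a butenolide is new. The 14-membered carbocycle closes in the 14-exo-trig mode with respect to the new ring: attack is at the alkene carbon bound to C14, the radical is left on C15 outside the carbocycle, and the C1=C15 bond is endocyclic only to the lactone that already exists. The new stereocentre C1 (R) is controlled by C14, since the radical should enter the planar butenolide on the face anti to the C13 side chain and give the trans C1/C14 lactone. The step needs C2 over C4 attack (secured by the methyl group on C4 and by the strain of the alternative 12-membered ring), cyclisation over intermolecular reaction (high dilution; the stabilised allyl radical adds only slowly to the unactivated alkenes of the chain), and retention of the E geometry at C3=C4 (allyl radicals rotate slowly and the β-scission is fast).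

Step 15
Reactants: 22 macrocyclic tetraene
Product: 23 (1R,3S,4S,7S,13S,14R,11E)-13-acetoxy-3,4-epoxy-7-(tert-butyldimethylsilyloxy)cembra-8(19),11,15(17)-trien-16,14-olide
Conditions: ent-Shi ketone (L-fructose-derived, 0.5 equiv), KHSO5 (as 2KHSO5·KHSO4·K2SO4), K2CO3, Bu4NHSO4, MeCN/CH2(OMe)2/aq. Na2B4O7–Na2EDTA buffer, −10 → 0 °C
Reagents that add atoms: potassium peroxymonosulfate, [K+].[O-]S(=O)(=O)OO
Why: Shi epoxidation with the same catalyst enantiomer as in step 4, which should give the S,S trans-epoxide of the E-alkene. C3=C4 is the only electron-rich trisubstituted alkene: C11=C12 carries the allylic acetate, C8=C19 is 1,1-disubstituted (a poor substrate for this ketone) and shielded by the silyl ether, and C15=C17 is acceptor-substituted.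

Step 16
Reactants: 23 epoxy silyl ether
Product: 24 (1R,3S,4S,7S,13S,14R,11E)-13-acetoxy-3,4-epoxy-7-hydroxycembra-8(19),11,15(17)-trien-16,14-olide
Conditions: TASF [(Me2N)3S+ Me3SiF2−], DMF/H2O (20:1), 0 °C → rt
Reagents that add atoms: none
Why: Fluoride-induced desilylation under nearly neutral conditions, so that neither acid (transannular opening of the epoxide by the C7 hydroxyl) nor strong base (acetate loss, Michael addition to the lactone) intervenes. The alcohol is not stored but taken on at once.

Step 17
Reactants: 24 7S alcohol
Product: 26 (1R,3S,4S,7R,13S,14R,11E)-13-acetoxy-3,4-epoxy-7-hydroperoxycembra-8(19),11,15(17)-trien-16,14-olide, via mesylate 25 (not isolated)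
Conditions: MsCl, Et3N, CH2Cl2, −70 °C; then anhydrous H2O2 in Et2O, −110 → −78 °C
Reagents that add atoms: hydrogen peroxide, OO
Why: Perhydrolysis of a secondary allylic mesylate: in the weakly ionising ether at very low temperature neutral H2O2 should displace the sulfonate at C7 by SN2 with inversion (7S → 7R). No base, metal or reductant is present that would harm the hydroperoxide, the epoxide or the methylene lactone.

## Compound list

1 | (2E,6E)-farnesol | OC/C=C(\C)CC/C=C(\C)CCC=C(C)C | starting material
2 | (2E,6E)-farnesyl 4-methoxybenzyl ether | COc1ccc(COC/C=C(\C)CC/C=C(\C)CCC=C(C)C)cc1 | intermediate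
3 | (2E,6E,10E)-12-(4-methoxybenzyloxy)-2,6,10-trimethyldodeca-2,6,10-trienal | COc1ccc(COC/C=C(\C)CC/C=C(\C)CC/C=C(\C)C=O)cc1 | intermediate (not isolated)
4 | (2E,6E,10E)-12-(4-methoxybenzyloxy)-2,6,10-trimethyldodeca-2,6,10-trien-1-ol | COc1ccc(COC/C=C(\C)CC/C=C(\C)CC/C=C(\C)CO)cc1 | intermediate
5 | (2E,6E,10E)-12-(4-methoxybenzyloxy)-2,6,10-trimethyldodeca-2,6,10-trienyl acetate | COc1ccc(COC/C=C(\C)CC/C=C(\C)CC/C=C(\C)COC(C)=O)cc1 | intermediate
6 | (2E,10E)-(6S,7S)-6,7-epoxy-12-(4-methoxybenzyloxy)-2,6,10-trimethyldodeca-2,10-dienyl acetate | COc1ccc(COC/C=C(\C)CC[C@@H]2O[C@@]2(C)CC/C=C(\C)COC(C)=O)cc1 | intermediate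
7 | (2E,7S,10E)-7-hydroxy-12-(4-methoxybenzyloxy)-2,10-dimethyl-6-methylidenedodeca-2,10-dienyl acetate | COc1ccc(COC/C=C(\C)CC[C@H](O)C(=C)CC/C=C(\C)COC(C)=O)cc1 | intermediate (not isolated)
8 | (2E,7S,10E)-12-(4-methoxybenzyloxy)-2,10-dimethyl-6-methylidenedodeca-2,10-diene-1,7-diol | COc1ccc(COC/C=C(\C)CC[C@H](O)C(=C)CC/C=C(\C)CO)cc1 | intermediate
9 | (2E,7S,10E)-7-hydroxy-12-(4-methoxybenzyloxy)-2,10-dimethyl-6-methylidenedodeca-2,10-dienal | COc1ccc(COC/C=C(\C)CC[C@H](O)C(=C)CC/C=C(\C)C=O)cc1 | intermediate
10 | (2E,7S,10E)-7-(tert-butyldimethylsilyloxy)-12-(4-methoxybenzyloxy)-2,10-dimethyl-6-methylidenedodeca-2,10-dienal | COc1ccc(COC/C=C(\C)CC[C@H](O[Si](C)(C)C(C)(C)C)C(=C)CC/C=C(\C)C=O)cc1 | intermediate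
11 | 3-methylideneoxolan-2-one (α-methylene-γ-butyrolactone) | C=C1CCOC1=O | starting material
12 | sodium benzenesulfinate | [Na+].[O-]S(=O)c1ccccc1 | starting material
13 | 3-iodo-3-(phenylsulfonylmethyl)oxolan-2-one (racemic) | O=C1OCCC1(I)CS(=O)(=O)c1ccccc1 | intermediate (not isolated)
14 | (E)-3-(phenylsulfonylmethylidene)oxolan-2-one | O=C1OCC/C1=C\S(=O)(=O)c1ccccc1 | intermediate (not isolated)
15 | 3-(phenylsulfonylmethyl)furan-2(5H)-one | O=C1OCC=C1CS(=O)(=O)c1ccccc1 | intermediate
16 | 2-(tert-butyldimethylsilyloxy)-3-(phenylsulfonylmethyl)furan | CC(C)(C)[Si](C)(C)Oc1occc1CS(=O)(=O)c1ccccc1 | intermediate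
17 | trichlorosilyl ether of 18 (13S,14R) | COc1ccc(COC/C=C(\C)CC[C@H](O[Si](C)(C)C(C)(C)C)C(=C)CC/C=C(\C)[C@H](O[Si](Cl)(Cl)Cl)[C@@H]2OC(=O)C(CS(=O)(=O)c3ccccc3)=C2)cc1 | intermediate (not isolated)
18 | (5R)-5-[(1S,2E,7S,10E)-7-(tert-butyldimethylsilyloxy)-1-hydroxy-12-(4-methoxybenzyloxy)-2,10-dimethyl-6-methylidenedodeca-2,10-dienyl]-3-(phenylsulfonylmethyl)furan-2(5H)-one | COc1ccc(COC/C=C(\C)CC[C@H](O[Si](C)(C)C(C)(C)C)C(=C)CC/C=C(\C)[C@H](O)[C@@H]2OC(=O)C(CS(=O)(=O)c3ccccc3)=C2)cc1 | intermediate
19 | 13-acetate of 18 | COc1ccc(COC/C=C(\C)CC[C@H](O[Si](C)(C)C(C)(C)C)C(=C)CC/C=C(\C)[C@H](OC(C)=O)[C@@H]2OC(=O)C(CS(=O)(=O)c3ccccc3)=C2)cc1 | intermediate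
20 | (5R)-5-[(1S,2E,7S,10E)-1-acetoxy-7-(tert-butyldimethylsilyloxy)-12-hydroxy-2,10-dimethyl-6-methylidenedodeca-2,10-dienyl]-3-(phenylsulfonylmethyl)furan-2(5H)-one | OC/C=C(\C)CC[C@H](O[Si](C)(C)C(C)(C)C)C(=C)CC/C=C(\C)[C@H](OC(C)=O)[C@@H]1OC(=O)C(CS(=O)(=O)c2ccccc2)=C1 | intermediate
21 | seco allylic bromide: 12-bromo analogue of 20 | BrC/C=C(\C)CC[C@H](O[Si](C)(C)C(C)(C)C)C(=C)CC/C=C(\C)[C@H](OC(C)=O)[C@@H]1OC(=O)C(CS(=O)(=O)c2ccccc2)=C1 | intermediate
22 | (1R,7S,13S,14R,3E,11E)-13-acetoxy-7-(tert-butyldimethylsilyloxy)cembra-3,8(19),11,15(17)-tetraen-16,14-olide | C=C1C(=O)O[C@@H]2[C@@H]1C/C=C(\C)CC[C@H](O[Si](C)(C)C(C)(C)C)C(=C)CC/C=C(\C)[C@@H]2OC(C)=O | intermediate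
23 | (1R,3S,4S,7S,13S,14R,11E)-13-acetoxy-3,4-epoxy-7-(tert-butyldimethylsilyloxy)cembra-8(19),11,15(17)-trien-16,14-olide | C=C1C(=O)O[C@@H]2[C@@H]1C[C@@H]1O[C@@]1(C)CC[C@H](O[Si](C)(C)C(C)(C)C)C(=C)CC/C=C(\C)[C@@H]2OC(C)=O | intermediate
24 | (1R,3S,4S,7S,13S,14R,11E)-13-acetoxy-3,4-epoxy-7-hydroxycembra-8(19),11,15(17)-trien-16,14-olide | C=C1C(=O)O[C@@H]2[C@@H]1C[C@@H]1O[C@@]1(C)CC[C@H](O)C(=C)CC/C=C(\C)[C@@H]2OC(C)=O | intermediate
25 | 7S methanesulfonate of 24 | C=C1C(=O)O[C@@H]2[C@@H]1C[C@@H]1O[C@@]1(C)CC[C@H](OS(C)(=O)=O)C(=C)CC/C=C(\C)[C@@H]2OC(C)=O | intermediate (not isolated)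
26 | (1R,3S,4S,7R,13S,14R,11E)-13-acetoxy-3,4-epoxy-7-hydroperoxycembra-8(19),11,15(17)-trien-16,14-olide (CNP0166375.2) | C=C1C(=O)O[C@@H]2[C@@H]1C[C@@H]1O[C@@]1(C)CC[C@@H](OO)C(=C)CC/C=C(\C)[C@@H]2OC(C)=O | target

## Step count and least certain steps

Total: 17 steps. Longest linear sequence: 15 steps (1–7, then 10–17); the butenolide branch is 2 steps (8 and 9).

**Step 14 (key step).** The stabilised allyl radical may add too slowly to a butenolide β-carbon that is γ-branched and α-substituted. Chain termination (allyl–allyl or allyl–stannyl coupling), erosion of alkene geometry by reversible sulfonyl-radical addition, or closure on the wrong butenolide face could then take over. The fallback uses known chemistry (tin-hydride-mediated allyl-radical macrocyclisation onto an unsaturated carbonyl acceptor, then α-methylenation). It sets out from aldehyde 10 and returns at 22. Aldehyde 10 is combined, under the conditions of step 10, with commercial 2-(trimethylsilyloxy)furan to give the unsubstituted butenolide aldol adduct F1. Acetylation gives acetate F2, DDQ gives allylic alcohol F3, and CBr4/PPh3 gives bromide F4. Slow addition of Bu3SnH/AIBN to F4 in boiling benzene at high dilution closes the ring to the saturated trans-fused lactone F5. LiN(SiMe3)2 at −78 °C (the lactone is more acidic than the acetate) and CH2=NMe2+ I− give Mannich base F6, which MeI and then NaHCO3 convert into 22. This costs two more steps and gives up the direct unveiling of the methylene.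

**Step 17.** The allylic mesylate may ionise or be attacked at the terminal methylene carbon, leading to loss of configurational purity at C7 and to allylic transposition. The epoxide oxygen or elimination to the diene may also intervene. The fallback sets out from 24 and returns at 24 and 26. It gives up stereospecificity: mesylate 25 is allowed to react with ethereal H2O2 through the ion pair (−40 °C), the C7 epimers, which are diastereomers, are separated, and the unwanted 7S hydroperoxide F7 is reduced with PPh3 to alcohol 24 and resubmitted.

**Step 10.** The simple diastereoselection of a 3-substituted silyloxyfuran with an α-branched enal is not secure; furan dienolates can turn syn-selective, and the sulfone may bind the silicon catalyst. The fallback sets out from 10 and 16 and returns at 19. The (S,S)-configured catalyst is used so that the syn adduct F8 (13R,14R) is formed, and C13 is inverted in a Mitsunobu reaction with AcOH (PPh3, DIAD, PhMe, 0 °C), which gives acetate 19 directly and replaces step 11.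

**Step 15.** The conformational bias of the macrocycle may override the chiral ketone (poor facial selectivity), and the basic peroxide medium may attack the methylene lactone. The fallback sets out from 22 and returns at 23. It uses substrate control: NBS in aqueous THF gives bromohydrin F11 (bromonium ion on the exposed face, water at C4), and Ag2O closes it to 23. This puts the oxygen on the face opposite to the one an electrophile attacks. If the exposed face is instead the required one, dimethyldioxirane in acetone would be used directly, which needs no new compound.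

**Step 5.** Proton removal from the C9 methylene instead of the C19 methyl group would give the in-chain alkene, and the epoxide may rearrange to a ketone. The fallback sets out from 5 and returns at 7 (then methanolysis to 8 as in step 5). Photo-oxygenation (O2, tetraphenylporphyrin, hν, CH2Cl2) of the only electron-rich alkene gives, by the Schenck ene reaction, the racemic secondary allylic hydroperoxide F9 (the tertiary regioisomer is removed). Kornblum–DeLaMare dehydration (Ac2O, pyridine) gives enone F10. Corey–Bakshi–Shibata reduction with the (R)-oxazaborolidine and BH3·SMe2 sets 7S, the α-branched vinyl group acting as the large substituent.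

## Further compounds

F1 | step 14 | (13S,14R)-aldol adduct of 10 with unsubstituted butenolide | COc1ccc(COC/C=C(\C)CC[C@H](O[Si](C)(C)C(C)(C)C)C(=C)CC/C=C(\C)[C@H](O)[C@@H]2OC(=O)C=C2)cc1
F2 | step 14 | 13-acetate of F1 | COc1ccc(COC/C=C(\C)CC[C@H](O[Si](C)(C)C(C)(C)C)C(=C)CC/C=C(\C)[C@H](OC(C)=O)[C@@H]2OC(=O)C=C2)cc1
F3 | step 14 | C2 allylic alcohol from F2 | OC/C=C(\C)CC[C@H](O[Si](C)(C)C(C)(C)C)C(=C)CC/C=C(\C)[C@H](OC(C)=O)[C@@H]1OC(=O)C=C1
F4 | step 14 | C2 allylic bromide from F3 | BrC/C=C(\C)CC[C@H](O[Si](C)(C)C(C)(C)C)C(=C)CC/C=C(\C)[C@H](OC(C)=O)[C@@H]1OC(=O)C=C1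
F5 | step 14 | (1R,7S,13S,14R,3E,11E)-13-acetoxy-7-(tert-butyldimethylsilyloxy)cembra-3,8(19),11-trien-16,14-olide with C15H2 (saturated lactone) | C1C(=O)O[C@@H]2[C@@H]1C/C=C(\C)CC[C@H](O[Si](C)(C)C(C)(C)C)C(=C)CC/C=C(\C)[C@@H]2OC(C)=O
F6 | step 14 | 15-(dimethylaminomethyl) derivative of F5 (Mannich base, C15 unassigned) | CN(C)CC1C(=O)O[C@@H]2[C@@H]1C/C=C(\C)CC[C@H](O[Si](C)(C)C(C)(C)C)C(=C)CC/C=C(\C)[C@@H]2OC(C)=O
F7 | step 17 | 7S epimer of 26 | C=C1C(=O)O[C@@H]2[C@@H]1C[C@@H]1O[C@@]1(C)CC[C@H](OO)C(=C)CC/C=C(\C)[C@@H]2OC(C)=O
F8 | step 10 | (13R,14R)-syn aldol adduct, C13 epimer of 18 | COc1ccc(COC/C=C(\C)CC[C@H](O[Si](C)(C)C(C)(C)C)C(=C)CC/C=C(\C)[C@@H](O)[C@@H]2OC(=O)C(CS(=O)(=O)c3ccccc3)=C2)cc1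
F9 | step 5 | racemic (2E,10E)-7-hydroperoxy-12-(4-methoxybenzyloxy)-2,10-dimethyl-6-methylidenedodeca-2,10-dienyl acetate | COc1ccc(COC/C=C(\C)CCC(OO)C(=C)CC/C=C(\C)COC(C)=O)cc1
F10 | step 5 | (2E,10E)-12-(4-methoxybenzyloxy)-2,10-dimethyl-6-methylidene-7-oxododeca-2,10-dienyl acetate | COc1ccc(COC/C=C(\C)CCC(=O)C(=C)CC/C=C(\C)COC(C)=O)cc1
F11 | step 15 | (3R,4S)-3-bromo-4-hydroxy derivative of 22 (bromohydrin) | C=C1C(=O)O[C@@H]2[C@@H]1C[C@@H](Br)[C@@](C)(O)CC[C@H](O[Si](C)(C)C(C)(C)C)C(=C)CC/C=C(\C)[C@@H]2OC(C)=O
A1 | alternative 1 | (3S,4S)-epoxide seco chain: saturated lactone with C13 silyl ether, 7E alkene and methyl alkyne | C1C(=O)O[C@@H](CO[Si](C)(C)C(C)(C)C)[C@@H]1C[C@@H]1O[C@@]1(C)CC/C=C(\C)CCC#CC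
A2 | alternative 1 | (3R)-α-chloro methyl ketone fragment (fragment 1) | C1C(=O)O[C@@H](CO[Si](C)(C)C(C)(C)C)[C@@H]1C[C@@H](Cl)C(C)=O
A3 | alternative 1 | (E)-4-methylnon-3-en-7-ynylmagnesium bromide (fragment 2) | Br[Mg]CC/C=C(\C)CCC#CC
A4 | alternative 2 | methylene lactone macrocycle with 3,4-epoxide, 7E,11E-diene and 13-silyl ether | C=C1C(=O)O[C@@H]2[C@@H]1C[C@@H]1O[C@@]1(C)CC/C=C(\C)CC/C=C(\C)[C@@H]2O[Si](C)(C)C(C)(C)C
A5 | alternative 2 | macrocyclic trans-homopropargylic alcohol (C1 ethynyl, C14 hydroxyl, 13-silyl ether) | C#C[C@H]1C[C@@H]2O[C@@]2(C)CC/C=C(\C)CC/C=C(\C)[C@H](O[Si](C)(C)C(C)(C)C)[C@@H]1O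
A6 | alternative 3 | macrocyclic 13-triethylsilyl ether with 7E,11E-diene, epoxide and saturated lactone | C1C(=O)O[C@@H]2[C@@H]1C[C@@H]1O[C@@]1(C)CC/C=C(\C)CC/C=C(\C)[C@@H]2O[Si](CC)(CC)CC
A7 | alternative 3 | seco ynal: C13 aldehyde on the saturated lactone, methyl-capped C11≡C12 alkyne | C1C(=O)O[C@@H](C=O)[C@@H]1C[C@@H]1O[C@@]1(C)CC/C=C(\C)CCC#CC
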